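**Retrosynthetic overview**
- Feature: in the tetrahydrofuran ring (O1, C2 aryl, C3 CH2O, C4 benzyl, C5) C5 is a bare CH2 between O1 and C4, and H-3 and H-4 are cis. C5 can therefore be a CO-derived carbon added together with H, syn, across a C3=C4 alkene.
- Late stage: the angelate C–O bond is cut to the primary alcohol and angelic acid, and C5–H goes back to the C5–OH lactol.
- Key disconnection: C4–C5 and O1–C5 of the lactol, giving CO/H2 and an acyclic Z-trisubstituted allylic alcohol. The tetrahydrofuran is the only ring formed and it is closed in this step.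
- The allylic alcohol comes from its enone by asymmetric reduction, and the enone from an alkenyl iodide and 3,4-dimethoxybenzaldehyde (C2–C3 bond).
- The alkenyl iodide comes from trans-hydrostannation of 4-(3,4-dimethoxyphenyl)but-2-yn-1-ol, made from propargyl alcohol and 3,4-dimethoxybenzyl chloride.

Key step: step 8

Assumption: in the oxazaborolidine reduction the Z-trisubstituted, α-branched alkenyl group is taken to act as the larger ketone substituent, and the catalyst is defined as the antipode that gives the R carbinol.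

Remark: ring numbering O1, C2 (aryl), C3 (CH2O), C4 (benzyl), C5 is used for all intermediates. The carbinol centre of the acyclic allylic alcohol has the same spatial arrangement as C2 of leoligin (S) but carries the descriptor R, because the alkenyl carbon outranks the aryl carbon in the acyclic compound.

**Route**

Step 1
Reactants: 1 propargyl alcohol (prop-2-yn-1-ol); 2 3,4-dimethoxybenzyl chloride
Product: 4 4-(3,4-dimethoxyphenyl)but-2-yn-1-ol, via bromomagnesium acetylide alkoxide 3 (not isolated)
Conditions: EtMgBr (2.1 equiv), THF, 0 °C to rt; then CuCl (10 mol%), 2, 50 °C; H2O work-up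
Reagents that add atoms: none
Why: Copper-catalysed alkylation of the magnesium acetylide by the reactive benzylic chloride forms the sp–sp3 C–C bond while the hydroxyl is masked as its magnesium alkoxide; no stereocentre is involved.

Step 2
Reactants: 4 4-(3,4-dimethoxyphenyl)but-2-yn-1-ol
Product: 5 (Z)-4-(3,4-dimethoxyphenyl)-2-(tributylstannyl)but-2-en-1-ol (tin cis to the benzylic CH2)
Conditions: Bu3SnH (1.1 equiv), [Cp*RuCl]4 (1.5 mol%), CH2Cl2, rt
Reagents that add atoms: tributyltin hydride, CCCC[SnH](CCCC)CCCC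
Why: Hydroxyl-directed ruthenium-catalysed trans-hydrostannation of a propargylic alcohol puts tin on the alkyne carbon next to the carbinol and H anti to it, which fixes the alkene geometry.

Step 3
Reactants: 5 (Z)-4-(3,4-dimethoxyphenyl)-2-(tributylstannyl)but-2-en-1-ol
Product: 6 (Z)-4-(3,4-dimethoxyphenyl)-2-iodobut-2-en-1-ol (iodine cis to the benzylic CH2)
Conditions: I2 (1.05 equiv), CH2Cl2, 0 °C; aq Na2S2O3
Reagents that add atoms: iodine, II
Why: Iododestannylation of an alkenylstannane is an ipso substitution with retention of alkene geometry, and I2 alone at 0 °C should not iodinate the dimethoxyarene.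

Step 4
Reactants: 6 (Z)-4-(3,4-dimethoxyphenyl)-2-iodobut-2-en-1-ol
Product: 7 tert-butyl{[(Z)-4-(3,4-dimethoxyphenyl)-2-iodobut-2-en-1-yl]oxy}dimethylsilane
Conditions: TBSCl, imidazole, CH2Cl2, 0 °C to rt
Reagents that add atoms: tert-butyldimethylsilyl chloride, CC(C)(C)[Si](C)(C)Cl
Why: Imidazole-mediated silylation of the primary alcohol protects the future C3 hydroxymethyl group through the organolithium, hydroformylation and Lewis acid steps.

Step 5
Reactants: 7 tert-butyl{[(Z)-4-(3,4-dimethoxyphenyl)-2-iodobut-2-en-1-yl]oxy}dimethylsilane; 8 3,4-dimethoxybenzaldehyde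
Product: 10 rac-(Z)-2-{[(tert-butyldimethylsilyl)oxy]methyl}-1,4-bis(3,4-dimethoxyphenyl)but-2-en-1-ol (carbinol carbon cis to the benzylic CH2), via vinyllithium 9 (not isolated)
Conditions: t-BuLi (2.1 equiv), Et2O, −78 °C; then 8 in THF, −78 to −40 °C; H2O
Reagents that add atoms: none
Why: Iodine–lithium exchange is faster than deprotonation and retains alkene geometry, and 1,2-addition of the alkenyllithium to the aldehyde forms the C2–C3 bond; the carbinol centre is formed racemic and is set in steps 6 and 7.

Step 6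
Reactants: 10 rac-(Z)-2-{[(tert-butyldimethylsilyl)oxy]methyl}-1,4-bis(3,4-dimethoxyphenyl)but-2-en-1-ol
Product: 11 (Z)-2-{[(tert-butyldimethylsilyl)oxy]methyl}-1,4-bis(3,4-dimethoxyphenyl)but-2-en-1-one
Conditions: Dess–Martin periodinane, NaHCO3, CH2Cl2, 0 °C to rt
Reagents that add atoms: none
Why: Dess–Martin oxidation of a benzylic, allylic secondary alcohol under buffered, non-nucleophilic conditions should leave the Z alkene and the silyl ether untouched.

Step 7
Reactants: 11 (Z)-2-{[(tert-butyldimethylsilyl)oxy]methyl}-1,4-bis(3,4-dimethoxyphenyl)but-2-en-1-one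
Product: 12 (1R,2Z)-2-{[(tert-butyldimethylsilyl)oxy]methyl}-1,4-bis(3,4-dimethoxyphenyl)but-2-en-1-ol
Conditions: 2-methyl-CBS-oxazaborolidine (0.5 equiv, antipode giving 12), catecholborane (2 equiv), toluene, −78 °C; MeOH, aq NaHCO3
Reagents that add atoms: none
Why: Corey–Bakshi–Shibata reduction, in which the ketone binds boron anti to its larger substituent (taken as the branched alkenyl group) and hydride is delivered to one carbonyl face, sets the carbinol centre as R (the future C2); catecholborane at low temperature reduces 1,2 without hydroborating the alkene.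

Step 8
Reactants: 12 (1R,2Z)-2-{[(tert-butyldimethylsilyl)oxy]methyl}-1,4-bis(3,4-dimethoxyphenyl)but-2-en-1-ol
Product: 14 (3R,4R,5S)-4-{[(tert-butyldimethylsilyl)oxy]methyl}-3-(3,4-dimethoxybenzyl)-5-(3,4-dimethoxyphenyl)tetrahydrofuran-2-ol as both anomers, via hydroxy aldehyde 13 (not isolated)
Conditions: Rh(acac)(CO)2 (3 mol%), P(O-2,4-tBu2C6H3)3 (12 mol%), CO/H2 (1:1, 40 bar), toluene, 70 °C
Reagents that add atoms: carbon monoxide, [C-]#[O+]
Why: Proposed new method: a monovalent rhodium hydride carrying one bulky phosphite should add syn across C3=C4 with H to the fully substituted C3 and rhodium to the CH carbon C4; CO insertion with retention and hydrogenolysis then give hydroxy aldehyde 13 (C4–C5 bond), and the C2 hydroxyl adds to the formyl carbon in a 5-exo-trig closure (O1–C5 bond) to form the tetrahydrofuran ring as lactol 14. The closest known reactions are hydroformylation of simple allylic alcohols to 2-hydroxytetrahydrofurans, bulky-phosphite rhodium hydroformylation of trisubstituted alkenes at the CH carbon, and hydroformylation of 1,1-disubstituted allylic alcohols controlled by the allylic stereocentre; the combination on an acyclic Z-trisubstituted allylic alcohol that sets two stereocentres is not established. C3 is controlled by C2 through 1,3-allylic strain: the benzylic CH2 cis to C2 holds the C2–H in the alkene plane, so hydroxyl and aryl lie on opposite faces and the catalyst should add from the hydroxyl face, anti to the aryl group, which puts the C2 aryl and C3 CH2OSi groups trans. C4 is controlled by the alkene geometry, because syn delivery of H to C3 and formyl to C4 of the Z alkene makes H-3 and H-4 cis. The step needs regioselectivity for C4, facial selectivity and suppression of alkene migration towards the benzylic CH2; the substitution pattern, the allylic strain and a high CO pressure over a π-acidic phosphite are relied on for these.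

Step 9
Reactants: 14 (3R,4R,5S)-4-{[(tert-butyldimethylsilyl)oxy]methyl}-3-(3,4-dimethoxybenzyl)-5-(3,4-dimethoxyphenyl)tetrahydrofuran-2-ol
Product: 15 tert-butyl{[(2S,3R,4R)-4-(3,4-dimethoxybenzyl)-2-(3,4-dimethoxyphenyl)tetrahydrofuran-3-yl]methoxy}dimethylsilane
Conditions: Et3SiH (3 equiv), BF3·OEt2 (1.5 equiv), CH2Cl2, −78 to −40 °C; aq NaHCO3
Reagents that add atoms: none
Why: Ionic hydrogenation of the lactol: BF3 ionises the anomeric hydroxyl to the cyclic oxocarbenium ion, which triethylsilane reduces at C5 (no stereocentre formed); low temperature is meant to spare the benzylic C2–O bond, the C4 centre and the silyl ether.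

Step 10
Reactants: 15 tert-butyl{[(2S,3R,4R)-4-(3,4-dimethoxybenzyl)-2-(3,4-dimethoxyphenyl)tetrahydrofuran-3-yl]methoxy}dimethylsilane
Product: 16 [(2S,3R,4R)-4-(3,4-dimethoxybenzyl)-2-(3,4-dimethoxyphenyl)tetrahydrofuran-3-yl]methanol
Conditions: TBAF, THF, 0 °C to rt
Reagents that add atoms: none
Why: Fluoride cleavage of the primary silyl ether does not affect the benzylic ether, the aryl methyl ethers or any stereocentre.

Step 11
Reactants: 16 [(2S,3R,4R)-4-(3,4-dimethoxybenzyl)-2-(3,4-dimethoxyphenyl)tetrahydrofuran-3-yl]methanol; 17 angelic acid ((Z)-2-methylbut-2-enoic acid)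
Product: 18 leoligin, [(2S,3R,4R)-4-(3,4-dimethoxybenzyl)-2-(3,4-dimethoxyphenyl)tetrahydrofuran-3-yl]methyl (Z)-2-methylbut-2-enoate
Conditions: PPh3, DIAD, THF, 0 °C to rt
Reagents that add atoms: none
Why: Mitsunobu esterification activates the primary alcohol and not the acid, so the angelate Z double bond is not exposed to acyl-activation conditions that isomerise it to the tiglate; the reacting carbon is not stereogenic.

**Compound list**
1 | propargyl alcohol (prop-2-yn-1-ol) | C#CCO | starting material
2 | 3,4-dimethoxybenzyl chloride | COc1ccc(CCl)cc1OC | starting material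
3 | bromomagnesium acetylide alkoxide of propargyl alcohol | Br[Mg]C#CCO[Mg]Br | intermediate
4 | 4-(3,4-dimethoxyphenyl)but-2-yn-1-ol | OCC#CCc1ccc(OC)c(OC)c1 | intermediate
5 | (Z)-4-(3,4-dimethoxyphenyl)-2-(tributylstannyl)but-2-en-1-ol | OC/C(=C/Cc1ccc(OC)c(OC)c1)[Sn](CCCC)(CCCC)CCCC | intermediate
6 | (Z)-4-(3,4-dimethoxyphenyl)-2-iodobut-2-en-1-ol | OC/C(I)=C/Cc1ccc(OC)c(OC)c1 | intermediate
7 | tert-butyl{[(Z)-4-(3,4-dimethoxyphenyl)-2-iodobut-2-en-1-yl]oxy}dimethylsilane | CC(C)(C)[Si](C)(C)OC/C(I)=C/Cc1ccc(OC)c(OC)c1 | intermediate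
8 | 3,4-dimethoxybenzaldehyde | COc1ccc(C=O)cc1OC | starting material
9 | {(E)-1-[(tert-butyldimethylsilyl)oxy]-4-(3,4-dimethoxyphenyl)but-2-en-2-yl}lithium (lithium in place of iodine, geometry retained) | CC(C)(C)[Si](C)(C)OC/C([Li])=C/Cc1ccc(OC)c(OC)c1 | intermediate
10 | rac-(Z)-2-{[(tert-butyldimethylsilyl)oxy]methyl}-1,4-bis(3,4-dimethoxyphenyl)but-2-en-1-ol | CC(C)(C)[Si](C)(C)OC/C(=C/Cc1ccc(OC)c(OC)c1)C(O)c1ccc(OC)c(OC)c1 | intermediate
11 | (Z)-2-{[(tert-butyldimethylsilyl)oxy]methyl}-1,4-bis(3,4-dimethoxyphenyl)but-2-en-1-one | CC(C)(C)[Si](C)(C)OC/C(=C/Cc1ccc(OC)c(OC)c1)C(=O)c1ccc(OC)c(OC)c1 | intermediate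
12 | (1R,2Z)-2-{[(tert-butyldimethylsilyl)oxy]methyl}-1,4-bis(3,4-dimethoxyphenyl)but-2-en-1-ol | CC(C)(C)[Si](C)(C)OC/C(=C/Cc1ccc(OC)c(OC)c1)[C@H](O)c1ccc(OC)c(OC)c1 | intermediate
13 | (2R,3R,4S)-3-{[(tert-butyldimethylsilyl)oxy]methyl}-2-(3,4-dimethoxybenzyl)-4-(3,4-dimethoxyphenyl)-4-hydroxybutanal | CC(C)(C)[Si](C)(C)OC[C@H]([C@H](O)c1ccc(OC)c(OC)c1)[C@@H](Cc1ccc(OC)c(OC)c1)C=O | intermediate
14 | (3R,4R,5S)-4-{[(tert-butyldimethylsilyl)oxy]methyl}-3-(3,4-dimethoxybenzyl)-5-(3,4-dimethoxyphenyl)tetrahydrofuran-2-ol (both anomers) | CC(C)(C)[Si](C)(C)OC[C@H]1[C@@H](Cc2ccc(OC)c(OC)c2)C(O)O[C@@H]1c1ccc(OC)c(OC)c1 | intermediate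
15 | tert-butyl{[(2S,3R,4R)-4-(3,4-dimethoxybenzyl)-2-(3,4-dimethoxyphenyl)tetrahydrofuran-3-yl]methoxy}dimethylsilane | CC(C)(C)[Si](C)(C)OC[C@H]1[C@@H](Cc2ccc(OC)c(OC)c2)CO[C@@H]1c1ccc(OC)c(OC)c1 | intermediate
16 | [(2S,3R,4R)-4-(3,4-dimethoxybenzyl)-2-(3,4-dimethoxyphenyl)tetrahydrofuran-3-yl]methanol | OC[C@H]1[C@@H](Cc2ccc(OC)c(OC)c2)CO[C@@H]1c1ccc(OC)c(OC)c1 | intermediate
17 | angelic acid, (Z)-2-methylbut-2-enoic acid | C/C=C(/C)C(=O)O | starting material
18 | leoligin | C/C=C(/C)C(=O)OC[C@H]1[C@@H](Cc2ccc(OC)c(OC)c2)CO[C@@H]1c1ccc(OC)c(OC)c1 | target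

**Totals**
Total step count: 11. Longest linear sequence: 11 steps (1 to 18).

**Steps most likely to fail**

Step 8 (proposed new method). The hindered trisubstituted alkene may insert too slowly. The C4 alkyl–rhodium may undergo β-hydride elimination towards the benzylic CH2, so the alkene migrates into conjugation. Facial selectivity may be incomplete, and C4 may epimerise through the open hydroxy aldehyde. The fallback sets out from 12 and comes back at 14, and replaces the catalytic step by stoichiometric hydroboration–carbonylation. 9-BBN (2.2 equiv, THF, 65 °C; the first equivalent is consumed by the hydroxyl) adds H and boron syn across C3=C4 under the same allylic-strain control, boron going to the CH carbon C4, to give the O,C-diboryl adduct F1. Carbonylation (CO, 1 atm) in the presence of KBH(OiPr)3 at 0 °C transfers the C4 alkyl group from boron to the new carbon with retention, giving the α-boryl alkoxide F2. Oxidation with H2O2 in pH 7 buffer releases hydroxy aldehyde 13, which closes to 14.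

Step 7. Hydride may be delivered with low facial selectivity if the aryl and alkenyl groups are not well differentiated; the enone may also lose its Z geometry before reduction. The fallback sets out from racemic 10 (steps 6 and 7 are then omitted) and comes back at 12, and replaces asymmetric reduction by separation of diastereomers. Esterification with (S)-2-methoxy-2-phenylacetic acid (DCC, DMAP, CH2Cl2) gives the ester of the R carbinol F3 and the ester of the S carbinol F4, which are separated by chromatography. Methanolysis of F3 (K2CO3, MeOH) gives 12.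

Step 9. The Lewis acid may ionise the benzylic C2–O bond of the electron-rich aryl ether, leading to epimerisation at C2 or reductive ring opening. The silyl ether may be lost, and proton loss from the oxocarbenium ion may erase the C4 configuration. The fallback sets out from 14 and comes back at 15, and avoids Lewis acid altogether. NaBH4 (MeOH, 0 °C) reduces the open form of the lactol to the 1,4-diol F5. TsCl in pyridine at 0 °C sulfonylates the primary hydroxyl selectively to give the primary tosylate F6. On warming in pyridine, F6 closes by 5-exo-tet displacement by the benzylic hydroxyl, with the C2–O bond untouched, to give 15.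

**Further compounds**
F1 | step 8 | O,C-bis(9-borabicyclo[3.3.1]nonan-9-yl) hydroboration adduct of 12 (boron on C4 syn to the new C3–H, second boron on the C2 oxygen) | CC(C)(C)[Si](C)(C)OC[C@H]([C@H](OB1C2CCCC1CCC2)c1ccc(OC)c(OC)c1)[C@@H](Cc1ccc(OC)c(OC)c1)B1C2CCCC1CCC2
F2 | step 8 | potassium α-boryl alkoxide from carbonylation of F1 (C4 bears CH(OK)–B(9-BBN)) | CC(C)(C)[Si](C)(C)OC[C@H]([C@H](OB1C2CCCC1CCC2)c1ccc(OC)c(OC)c1)[C@@H](Cc1ccc(OC)c(OC)c1)C(O[K])B1C2CCCC1CCC2
F3 | step 7 | (1R,2Z)-2-{[(tert-butyldimethylsilyl)oxy]methyl}-1,4-bis(3,4-dimethoxyphenyl)but-2-en-1-yl (S)-2-methoxy-2-phenylacetate | CC(C)(C)[Si](C)(C)OC/C(=C/Cc1ccc(OC)c(OC)c1)[C@H](OC(=O)[C@@H](OC)c1ccccc1)c1ccc(OC)c(OC)c1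
F4 | step 7 | (1S,2Z)-2-{[(tert-butyldimethylsilyl)oxy]methyl}-1,4-bis(3,4-dimethoxyphenyl)but-2-en-1-yl (S)-2-methoxy-2-phenylacetate | CC(C)(C)[Si](C)(C)OC/C(=C/Cc1ccc(OC)c(OC)c1)[C@@H](OC(=O)[C@@H](OC)c1ccccc1)c1ccc(OC)c(OC)c1
F5 | step 9 | (1S,2R,3R)-2-{[(tert-butyldimethylsilyl)oxy]methyl}-3-(3,4-dimethoxybenzyl)-1-(3,4-dimethoxyphenyl)butane-1,4-diol | CC(C)(C)[Si](C)(C)OC[C@H]([C@H](O)c1ccc(OC)c(OC)c1)[C@@H](Cc1ccc(OC)c(OC)c1)CO
F6 | step 9 | (2R,3R,4S)-3-{[(tert-butyldimethylsilyl)oxy]methyl}-2-(3,4-dimethoxybenzyl)-4-(3,4-dimethoxyphenyl)-4-hydroxybutyl 4-methylbenzenesulfonate | CC(C)(C)[Si](C)(C)OC[C@H]([C@H](O)c1ccc(OC)c(OC)c1)[C@@H](Cc1ccc(OC)c(OC)c1)COS(=O)(=O)c1ccc(C)cc1
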